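The bicyclic core is cut into two acyclic pieces at C4a–C8a and C6–C7 (isochromene numbering; ring A carbocycle, ring B pyran). The plan exploits the C6(=O)–C7(O) α-ketol of ring A, a union of two carbonyl carbons of like polarity, and the nucleophilic C8a of the vinylogous ester O2–C1=C8a. In one flask an enaminone of biacetyl adds through C8a to C4a of a chiral hydroxy-ynal, the hydroxyl closes ring B, and a chiral triazolylidene then reverses the polarity of the C6 aldehyde, which adds to the C7 ketone and sets C7. Oleoylation of the tertiary alcohol completes the target.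

Key step: step 3

Assumption: the (5aS,10bR) antipode of the triazolium salt is taken to deliver the 7R configuration by analogy with related benzoin cyclisations; if the sense proves opposite, the (5aR,10bS) antipode is used without other change.

Step 1
Reactants: 1 (R)-pent-4-yn-2-ol
Product: 2 (R)-5-hydroxyhex-2-ynal
Conditions: n-BuLi (2.1 equiv), THF, −78 to −20 °C; DMF, −78 to 0 °C; reverse quench into cold aq. KH2PO4
Reagents that add atoms: N,N-dimethylformamide, CN(C)C=O
Why: Double deprotonation gives the alkoxide–acetylide dianion, whose carbon terminus is formylated by DMF (Bouveault-type formylation of a lithium acetylide), and the buffered reverse quench should release the ynal without conjugate addition of the liberated amine; the C3 stereocentre comes from the chiral pool and is not involved.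

Step 2
Reactants: 3 butane-2,3-dione (biacetyl)
Product: 4 (E)-5-(dimethylamino)pent-4-ene-2,3-dione
Conditions: 3 (4 equiv), N,N-dimethylformamide dimethyl acetal (1 equiv), toluene, 0 °C to rt; volatiles removed in vacuo
Reagents that add atoms: N,N-dimethylformamide dimethyl acetal, COC(OC)N(C)C
Why: Condensation of a methyl ketone with an amide acetal should give the E enaminone, and the excess of 3 together with the lower C–H acidity of the remaining acetyl group (now flanked by a vinylogous amide carbonyl) should stop the reaction after one condensation.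

Step 3
Reactants: 2 (R)-5-hydroxyhex-2-ynal; 4 (E)-5-(dimethylamino)pent-4-ene-2,3-dione
Product: 7 (3R,7R)-7-hydroxy-3,7-dimethyl-3,4-dihydro-6H-isochromene-6,8(7H)-dione, via aminodienal 5 (not isolated), via pyranylidene acetaldehyde 6 (not isolated)
Conditions: AcOH (2 equiv), CH2Cl2, 35 °C; then, in the same flask, N-methylmorpholine (3 equiv), (5aS,10bR)-2-(pentafluorophenyl)-5a,10b-dihydro-4H,6H-indeno[2,1-b][1,2,4]triazolo[4,3-d][1,4]oxazin-2-ium tetrafluoroborate (15 mol %), 0 °C to rt
Reagents that add atoms: none
Why: Proposed new method: acetic acid should promote Stork-enamine-type (Bohlmann–Rahtz-type) conjugate addition of the enaminone α-carbon C8a to the ynal β-carbon C4a, the side-chain hydroxyl then displaces dimethylamine at C1 (6-exo-trig addition to the protonated aminomethylene carbon, then elimination, as in the enaminone-to-chromone exchange) to close ring B, and after the switch to N-methylmorpholine the triazolylidene converts the C6 aldehyde into a carbene-bound enaminol (acyl anion equivalent) that adds to the C7 acetyl ketone (6-exo-trig) to close ring A. The closest known reactions are the amine/carbene-catalysed Michael–crossed-benzoin cascade of 1,3-dicarbonyl compounds with enals and the enantioselective intramolecular aldehyde–ketone benzoin cyclisation; the cross-conjugated C8a acyl group draws off part of the donor strength of O2, so the C6 aldehyde of 6 should stay electrophilic enough for carbene addition. The only new stereocentre, C7, is set by the chiral triazolium catalyst, which selects the face of the prochiral acetyl carbonyl, while C3 is carried unchanged from 2. The step is stereoconvergent in the C4a=C5 geometry, because push-pull conjugation and reversible protonation let the E and Z isomers of 6 interconvert and only the Z isomer can cyclise. Chemoselectivity for C7 over C8 is secured because C8 is a deactivated vinylogous-ester carbonyl whose attack would give a strained five-membered ring, and the redox (acyl azolium) pathway of ynals is avoided because the carbene is released only after the ynal is consumed. Dimethylamine should stay parked as its ammonium salt because N-methylmorpholine is the weaker base, so it cannot reopen ring B.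

Step 4
Reactants: 7 (3R,7R)-7-hydroxy-3,7-dimethyl-3,4-dihydro-6H-isochromene-6,8(7H)-dione; 8 oleoyl chloride
Product: 9 (3R,7R)-3,7-dimethyl-6,8-dioxo-3,4,7,8-tetrahydro-6H-isochromen-7-yl (9Z)-octadec-9-enoate
Conditions: 8 (1.5 equiv), Et3N (2 equiv), 4-(dimethylamino)pyridine (0.2 equiv), CH2Cl2, 0 °C to rt
Reagents that add atoms: none
Why: Nucleophilic-catalysis O-acylation of the tertiary α-ketol hydroxyl with an acid chloride should give the ester, leaving C3, C7 and the Z alkene of the chain untouched.

Compound list
1 | (R)-pent-4-yn-2-ol | C[C@@H](O)CC#C | starting material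
2 | (R)-5-hydroxyhex-2-ynal | C[C@@H](O)CC#CC=O | intermediate
3 | butane-2,3-dione (biacetyl) | CC(=O)C(C)=O | starting material
4 | (E)-5-(dimethylamino)pent-4-ene-2,3-dione | CN(C)/C=C/C(=O)C(C)=O | intermediate
5 | 4-[(dimethylamino)methylidene]-3-[(2R)-2-hydroxypropyl]-5,6-dioxohept-2-enal (mixture of alkene isomers, not isolated) | C[C@@H](O)CC(=CC=O)C(=CN(C)C)C(=O)C(C)=O | intermediate
6 | (2Z)-2-[(6R)-6-methyl-3-(2-oxopropanoyl)-5,6-dihydro-4H-pyran-4-ylidene]acetaldehyde (E and Z isomers interconvert, reactive Z isomer shown, not isolated) | O=C/C=C1/C[C@@H](C)OC=C1C(=O)C(C)=O | intermediate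
7 | (3R,7R)-7-hydroxy-3,7-dimethyl-3,4-dihydro-6H-isochromene-6,8(7H)-dione | O[C@]1(C)C(=O)C=C2C[C@@H](C)OC=C2C1=O | intermediate
8 | oleoyl chloride, (9Z)-octadec-9-enoyl chloride | CCCCCCCC/C=C\CCCCCCCC(=O)Cl | starting material
9 | (3R,7R)-3,7-dimethyl-6,8-dioxo-3,4,7,8-tetrahydro-6H-isochromen-7-yl (9Z)-octadec-9-enoate | CCCCCCCC/C=C\CCCCCCCC(=O)O[C@]1(C)C(=O)C=C2C[C@@H](C)OC=C2C1=O | target

Total steps: 4. Longest linear sequence: 3 steps (1 to 2 to 7 to 9, or 3 to 4 to 7 to 9).

Steps most likely to fail

Step 3. The carbene may add only sluggishly to the push-pull C6 aldehyde, or the benzoin closure may show poor facial selectivity at C7. The fallback sets out from 2 and builds the C6–C7 bond with normal polarity (aldol, then oxidation), giving up catalyst control of C7. Commercial 3-hydroxybutan-2-one is silylated (TBSCl, imidazole) to racemic 3-[(tert-butyldimethylsilyl)oxy]butan-2-one F1. Condensation with N,N-dimethylformamide dimethyl acetal gives (E)-4-[(tert-butyldimethylsilyl)oxy]-1-(dimethylamino)pent-1-en-3-one F2. Compound 2 and F2 are combined under the acid stage alone (AcOH, CH2Cl2) to give 2-[(6R)-3-{2-[(tert-butyldimethylsilyl)oxy]propanoyl}-6-methyl-5,6-dihydro-4H-pyran-4-ylidene]acetaldehyde F3. Enolisation toward C7 with LiN(SiMe3)2 at −78 °C should close ring A by intramolecular aldol addition to the C6 aldehyde, giving (3R)-7-[(tert-butyldimethylsilyl)oxy]-6-hydroxy-3,7-dimethyl-3,4,6,7-tetrahydro-8H-isochromen-8-one F4. Dess–Martin periodinane oxidises the C6 carbinol to (3R)-7-[(tert-butyldimethylsilyl)oxy]-3,7-dimethyl-3,4-dihydro-6H-isochromene-6,8(7H)-dione F5, expected as both C7 epimers. HF·pyridine removes the silyl group, and the C7 epimers (diastereomers because of C3) are separated by preparative HPLC into 7 and (3R,7S)-7-hydroxy-3,7-dimethyl-3,4-dihydro-6H-isochromene-6,8(7H)-dione F6. The route is rejoined at 7.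

Step 2. The condensation may run on to the bis-enaminone, or the basic medium may trigger self-condensation of biacetyl. The fallback sets out from 3 and masks one carbonyl first. Compound 3 is mono-ketalised (MeOH, HC(OMe)3, cat. p-toluenesulfonic acid) to 3,3-dimethoxybutan-2-one F7. Its only methyl ketone condenses with N,N-dimethylformamide dimethyl acetal (neat, 100 °C) to (E)-1-(dimethylamino)-4,4-dimethoxypent-1-en-3-one F8. Cleavage of the ketal with wet formic acid at rt returns to 4.

Step 1. The free hydroxy-ynal may be lost through conjugate addition of dimethylamine during the quench or through oligomerisation on concentration. The fallback sets out from 1 and separates carbon–carbon bond formation from adjustment of the oxidation level. The dianion of 1 (n-BuLi, THF) is hydroxymethylated with paraformaldehyde to (R)-hex-2-yne-1,5-diol F9. MnO2 in CH2Cl2 should oxidise only the propargylic primary alcohol, and filtration gives a neutral, amine-free solution of 2 that is used directly in step 3.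

Further compounds
F1 | step 3 | 3-[(tert-butyldimethylsilyl)oxy]butan-2-one (racemic) | CC(O[Si](C)(C)C(C)(C)C)C(C)=O
F2 | step 3 | (E)-4-[(tert-butyldimethylsilyl)oxy]-1-(dimethylamino)pent-1-en-3-one (racemic) | CN(C)/C=C/C(=O)C(C)O[Si](C)(C)C(C)(C)C
F3 | step 3 | 2-[(6R)-3-{2-[(tert-butyldimethylsilyl)oxy]propanoyl}-6-methyl-5,6-dihydro-4H-pyran-4-ylidene]acetaldehyde (epimers at the silyloxy carbon, Z isomer shown) | O=C/C=C1/C[C@@H](C)OC=C1C(=O)C(C)O[Si](C)(C)C(C)(C)C
F4 | step 3 | (3R)-7-[(tert-butyldimethylsilyl)oxy]-6-hydroxy-3,7-dimethyl-3,4,6,7-tetrahydro-8H-isochromen-8-one (mixture at C6 and C7) | CC1(O[Si](C)(C)C(C)(C)C)C(O)C=C2C[C@@H](C)OC=C2C1=O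
F5 | step 3 | (3R)-7-[(tert-butyldimethylsilyl)oxy]-3,7-dimethyl-3,4-dihydro-6H-isochromene-6,8(7H)-dione (C7 epimers) | CC1(O[Si](C)(C)C(C)(C)C)C(=O)C=C2C[C@@H](C)OC=C2C1=O
F6 | step 3 | (3R,7S)-7-hydroxy-3,7-dimethyl-3,4-dihydro-6H-isochromene-6,8(7H)-dione | O[C@@]1(C)C(=O)C=C2C[C@@H](C)OC=C2C1=O
F7 | step 2 | 3,3-dimethoxybutan-2-one | CC(=O)C(C)(OC)OC
F8 | step 2 | (E)-1-(dimethylamino)-4,4-dimethoxypent-1-en-3-one | CN(C)/C=C/C(=O)C(C)(OC)OC
F9 | step 1 | (R)-hex-2-yne-1,5-diol | C[C@@H](O)CC#CCO
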